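**Retrosynthetic overview**
1. The 2,3-dihydrofuran is made last, by dehydration of the C15 lactol, which comes from a 15,16-γ-lactone. That lactone and the 9,13-ether form together when the C9 alkoxide adds to C13 of a side-chain butenolide (oxa-Michael), the closure assumed in the biogenesis of prefuranic labdanes.
2. The 8β,17-epoxide comes from CH2 transfer to a 17-nor-8-ketone, the 9α-OH from a Rubottom oxidation, and the ketone from the 8(17)-alkene.
3. The 19,20-δ-lactone and the 6β-acetate both come from one acetaldehyde acetal that bridges O6 and O20 (hydride abstraction, then lactonisation).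
4. Rings A and B close in one oxidative radical polyene bicyclisation of a β-keto ester whose first alkene sits in that seven-membered acetal ring. The single C6 stereocentre, from (R)-epichlorohydrin, controls C4, C5 and C10.
5. Ring order: dioxepin (ring-closing metathesis), rings A and B, δ-lactone, epoxide, tetrahydrofuran plus γ-lactone, dihydrofuran.

Assumption: labdane numbering and the labdane stereoparent (5α-H, 10β-C20, C18 α-methyl and C19 β on C4) are used from 21 on; the acetal carbon in 16–23, C4 in 19 and 20 and C15 in 33 and 34 are unseparated epimer mixtures that converge later.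

**Step 1**
Reactants: 1 (R)-epichlorohydrin; 2 ethynyl(trimethyl)silane
Product: 4 (2R)-2-(prop-2-yn-1-yl)oxirane, via chlorohydrin 3 (not isolated)
Conditions: 2, n-BuLi, THF, −78 °C; BF3·OEt2 then 1, −78 °C; then K2CO3, MeOH, 0 °C to rt
Reagents that add atoms: none
Why: BF3-assisted SN2 opening of the epoxide at its CH2 terminus by the lithium acetylide (Yamaguchi alkynylation), then base closure of the chlorohydrin with loss of the C-silyl group, moves the epoxide without touching the C–O stereocentre, which is taken from 1.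

**Step 2**
Reactants: 4 (2R)-2-(prop-2-yn-1-yl)oxirane
Product: 5 (3R)-hex-1-en-5-yn-3-ol
Conditions: Me3SI, n-BuLi, THF, −10 °C to rt
Reagents that add atoms: trimethylsulfonium iodide C[S+](C)C.[I-]
Why: dimethylsulfonium methylide opens the epoxide at CH2 and the betaine eliminates Me2S to give the one-carbon-homologated allylic alcohol (sulfur-ylide epoxide homologation), with the stereocentre retained.

**Step 3**
Reactants: 5 (3R)-hex-1-en-5-yn-3-ol
Product: 7 (3R,5E)-6-iodo-5-methylhexa-1,5-dien-3-ol, via alkenylalane 6 (not isolated)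
Conditions: Me3Al, Cp2ZrCl2 (25 mol %), CH2Cl2, 0 °C to rt; then I2, THF, −30 °C
Reagents that add atoms: trimethylaluminium C[Al](C)C; iodine [I][I]
Why: zirconium-catalysed syn-carboalumination of the terminal alkyne (Negishi) puts CH3 on the inner carbon and Al on the terminus, and iodinolysis with retention gives the E-iodoalkene while the hydroxyl is carried as its aluminium alkoxide.

**Step 4**
Reactants: 8 tert-butyl(dimethyl)(prop-2-yn-1-yloxy)silane
Product: 9 methyl 4-{[tert-butyl(dimethyl)silyl]oxy}but-2-ynoate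
Conditions: n-BuLi, THF, −78 °C; ClCO2Me
Reagents that add atoms: methyl chloroformate COC(=O)Cl
Why: C-acylation of the lithium acetylide by the chloroformate.

**Step 5**
Reactants: 9 methyl 4-{[tert-butyl(dimethyl)silyl]oxy}but-2-ynoate
Product: 10 methyl (2Z)-3-({[tert-butyl(dimethyl)silyl]oxy}methyl)penta-2,4-dienoate
Conditions: CH2=CHMgBr, CuBr·SMe2, THF, −78 °C; NH4Cl (aq) at −78 °C
Reagents that add atoms: vinylmagnesium bromide C=C[Mg]Br
Why: syn-carbocupration (conjugate addition) of the vinylcopper reagent to the ynoate and cold protonation place CH2OSi cis to the ester.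

**Step 6**
Reactants: 10 methyl (2Z)-3-({[tert-butyl(dimethyl)silyl]oxy}methyl)penta-2,4-dienoate; 7 (3R,5E)-6-iodo-5-methylhexa-1,5-dien-3-ol
Product: 12 methyl (2Z,6E,9R)-3-({[tert-butyl(dimethyl)silyl]oxy}methyl)-9-hydroxy-7-methylundeca-2,6,10-trienoate, via alkylborane 11 (not isolated)
Conditions: 10, 9-BBN, THF, 0 °C to rt; then 7, Pd(dppf)Cl2 (5 mol %), K3PO4 (aq), DMF, rt
Reagents that add atoms: none
Why: 9-BBN adds only to the terminal vinyl group of 10 with boron on the CH2 terminus, and B-alkyl Suzuki–Miyaura coupling with the iodoalkene retains the E geometry.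

**Step 7**
Reactants: 12 methyl (2Z,6E,9R)-3-({[tert-butyl(dimethyl)silyl]oxy}methyl)-9-hydroxy-7-methylundeca-2,6,10-trienoate; 13 ethoxyethene
Product: 14 methyl (2Z,6E,9R)-3-({[tert-butyl(dimethyl)silyl]oxy}methyl)-9-(ethenyloxy)-7-methylundeca-2,6,10-trienoate
Conditions: 13 (solvent), Pd(OCOCF3)2 (1 mol %), 4,7-diphenyl-1,10-phenanthroline, Et3N, 40 °C
Reagents that add atoms: none
Why: palladium-catalysed transfer vinylation (transetherification) of the secondary alcohol, run far below the temperature at which the allyl vinyl ether would undergo Claisen rearrangement.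

**Step 8**
Reactants: 14 methyl (2Z,6E,9R)-3-({[tert-butyl(dimethyl)silyl]oxy}methyl)-9-(ethenyloxy)-7-methylundeca-2,6,10-trienoate; 15 2-methylidenepropane-1,3-diol
Product: 16 methyl (2Z,6E,9R)-3-({[tert-butyl(dimethyl)silyl]oxy}methyl)-9-(1-{[2-(hydroxymethyl)prop-2-en-1-yl]oxy}ethoxy)-7-methylundeca-2,6,10-trienoate
Conditions: 15 (4 equiv), PPTS (5 mol %), CH2Cl2, 0 °C
Reagents that add atoms: none
Why: acid-catalysed addition of one hydroxyl of the excess diol to the vinyl ether gives the mixed acetaldehyde acetal, whose new centre forms as both epimers and is harmless because this carbon later becomes the acetyl carbonyl.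

**Step 9**
Reactants: 16 methyl (2Z,6E,9R)-3-({[tert-butyl(dimethyl)silyl]oxy}methyl)-9-(1-{[2-(hydroxymethyl)prop-2-en-1-yl]oxy}ethoxy)-7-methylundeca-2,6,10-trienoate
Product: 17 methyl (2Z,6E,9R)-9-(1-{[2-(bromomethyl)prop-2-en-1-yl]oxy}ethoxy)-3-({[tert-butyl(dimethyl)silyl]oxy}methyl)-7-methylundeca-2,6,10-trienoate
Conditions: CBr4, PPh3, 2,6-lutidine, CH2Cl2, 0 °C
Reagents that add atoms: carbon tetrabromide BrC(Br)(Br)Br
Why: Appel bromination of the primary allylic alcohol, buffered so that the acetal survives.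

**Step 10**
Reactants: 17 methyl (2Z,6E,9R)-9-(1-{[2-(bromomethyl)prop-2-en-1-yl]oxy}ethoxy)-3-({[tert-butyl(dimethyl)silyl]oxy}methyl)-7-methylundeca-2,6,10-trienoate; 18 methyl 2-methyl-3-oxobutanoate
Product: 19 methyl (2Z,6E,9R)-3-({[tert-butyl(dimethyl)silyl]oxy}methyl)-9-{1-[(7-methoxy-6-methyl-2-methylidene-5,7-dioxoheptyl)oxy]ethoxy}-7-methylundeca-2,6,10-trienoate
Conditions: 18, NaH then n-BuLi, THF, 0 °C; 17, −78 to 0 °C
Reagents that add atoms: none
Why: γ-alkylation of the β-keto ester dianion (Weiler) by SN2 displacement of the allylic bromide, which is faster than any attack on the hindered conjugated ester.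

**Step 11**
Reactants: 19 methyl (2Z,6E,9R)-3-({[tert-butyl(dimethyl)silyl]oxy}methyl)-9-{1-[(7-methoxy-6-methyl-2-methylidene-5,7-dioxoheptyl)oxy]ethoxy}-7-methylundeca-2,6,10-trienoate
Product: 20 methyl (2Z,6E)-3-({[tert-butyl(dimethyl)silyl]oxy}methyl)-8-[(4R)-6-(5-methoxy-4-methyl-3,5-dioxopentyl)-2-methyl-4,7-dihydro-1,3-dioxepin-4-yl]-7-methylocta-2,6-dienoate
Conditions: second-generation Grubbs catalyst RuCl2(=CHPh)(PCy3)(H2IMes) (5 mol %), CH2Cl2 (5 mM), 40 °C
Reagents that add atoms: none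
Why: ring-closing metathesis of the vinyl and 1,1-disubstituted alkenes gives the seven-membered dioxepin, whose ring fixes the new trisubstituted alkene with C6 and C20 cis.

**Step 12**
Reactants: 20 methyl (2Z,6E)-3-({[tert-butyl(dimethyl)silyl]oxy}methyl)-8-[(4R)-6-(5-methoxy-4-methyl-3,5-dioxopentyl)-2-methyl-4,7-dihydro-1,3-dioxepin-4-yl]-7-methylocta-2,6-dienoate
Product: 21 dimethyl (13Z)-16-{[tert-butyl(dimethyl)silyl]oxy}-6β,20-(ethylidenedioxy)-3-oxolabda-8(17),13-diene-15,19-dioate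
Conditions: Mn(OAc)3·2H2O (2.2 equiv), Cu(OAc)2·H2O (1 equiv), degassed EtOH, 25–40 °C
Reagents that add atoms: none
Why: Proposed new method: trivalent manganese oxidises the β-keto ester to the C4 radical, which adds 6-endo to C5 of the ring alkene anti to the C6 side chain, the tertiary C10 radical then adds 6-endo to C9 on the only face the tether allows (trans ring fusion, acetal bridge 1,3-diaxial, hence O6 β), divalent copper oxidises the C8 radical to the 8(17)-alkene, and C4 forms with the ester β as usual for 2-methyl-3-oxo ester radicals; the closest known reaction is the Snider oxidative radical polyene cyclisation.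

**Step 13**
Reactants: 21 dimethyl (13Z)-16-{[tert-butyl(dimethyl)silyl]oxy}-6β,20-(ethylidenedioxy)-3-oxolabda-8(17),13-diene-15,19-dioate
Product: 23 dimethyl (13Z)-16-{[tert-butyl(dimethyl)silyl]oxy}-6β,20-(ethylidenedioxy)labda-8(17),13-diene-15,19-dioate, via tosylhydrazone 22 (not isolated)
Conditions: TsNHNH2, EtOH, 80 °C; then catecholborane, CHCl3, 0 °C; NaOAc·3H2O, 60 °C
Reagents that add atoms: none
Why: deoxygenation of the hindered C3 ketone through its tosylhydrazone (Kabalka variant of the Caglioti reduction) avoids the retro-Claisen cleavage that basic Wolff–Kishner conditions would cause.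

**Step 14**
Reactants: 23 dimethyl (13Z)-16-{[tert-butyl(dimethyl)silyl]oxy}-6β,20-(ethylidenedioxy)labda-8(17),13-diene-15,19-dioate
Product: 26 methyl (13Z)-6β-acetoxy-16-{[tert-butyl(dimethyl)silyl]oxy}-19-oxo-19,20-epoxylabda-8(17),13-dien-15-oate, via dioxepanylium salt 24 (not isolated), via hydroxy acetate 25 (not isolated)
Conditions: Ph3CBF4 (1.1 equiv), CH2Cl2, 0 °C; NaHCO3 (aq); then PPTS (10 mol %), benzene, 60 °C
Reagents that add atoms: water O
Why: Proposed new method: the trityl cation abstracts hydride from the acetal C–H to give the bridging 2-methyl-1,3-dioxepan-2-ylium ion, water adds and the orthoacid collapses with release of the less hindered primary O20 so that the acetyl group stays on the axial O6, and the freed C20 hydroxyl, 1,3-diaxial to the C19 ester, lactonises; the closest known reactions are the trityl-cation oxidation of cyclic acetals to hydroxy esters and the kinetic opening of cyclic orthoesters to the more hindered ester.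

**Step 15**
Reactants: 26 methyl (13Z)-6β-acetoxy-16-{[tert-butyl(dimethyl)silyl]oxy}-19-oxo-19,20-epoxylabda-8(17),13-dien-15-oate
Product: 27 methyl (13Z)-6β-acetoxy-16-{[tert-butyl(dimethyl)silyl]oxy}-8,19-dioxo-19,20-epoxy-17-norlabd-13-en-15-oate
Conditions: O3, CH2Cl2–MeOH, pyridine, −78 °C; Me2S
Reagents that add atoms: ozone [O-][O+]=O
Why: ozonolysis of the electron-rich 1,1-disubstituted alkene, which reacts far faster than the conjugated ester alkene.

**Step 16**
Reactants: 27 methyl (13Z)-6β-acetoxy-16-{[tert-butyl(dimethyl)silyl]oxy}-8,19-dioxo-19,20-epoxy-17-norlabd-13-en-15-oate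
Product: 29 methyl (13Z)-6β-acetoxy-9α-hydroxy-16-{[tert-butyl(dimethyl)silyl]oxy}-8,19-dioxo-19,20-epoxy-17-norlabd-13-en-15-oate, via silyl enol ether 28 (not isolated)
Conditions: TMSOTf, Et3N, CH2Cl2, 0 °C to rt; then DMDO, acetone, −40 °C; citric acid, MeOH
Reagents that add atoms: dimethyldioxirane CC1(C)OO1
Why: Rubottom oxidation, in which equilibrating silylation gives the more substituted 8(9)-enol ether and the dioxirane attacks its α face, away from the axial C20 and 6β-acetate, so C9 becomes 9α-OH with the side chain β.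

**Step 17**
Reactants: 29 methyl (13Z)-6β-acetoxy-9α-hydroxy-16-{[tert-butyl(dimethyl)silyl]oxy}-8,19-dioxo-19,20-epoxy-17-norlabd-13-en-15-oate
Product: 30 methyl (13Z)-6β-acetoxy-8β,17:19,20-diepoxy-9α-hydroxy-16-{[tert-butyl(dimethyl)silyl]oxy}-19-oxolabd-13-en-15-oate
Conditions: ICH2Cl, MeLi·LiBr (3 equiv each), THF, −78 °C
Reagents that add atoms: chloroiodomethane ClCI
Why: chloromethyllithium, generated in the presence of the ketone, adds to C8 from the α (equatorial) side because the β face carries the syn-axial C20 and 6β-acetate, and the β-alkoxide closes onto CH2Cl to give the 8β,17-epoxide (Matteson-type halomethyllithium epoxidation of a ketone).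

**Step 18**
Reactants: 30 methyl (13Z)-6β-acetoxy-8β,17:19,20-diepoxy-9α-hydroxy-16-{[tert-butyl(dimethyl)silyl]oxy}-19-oxolabd-13-en-15-oate
Product: 32 (13R)-6β-acetoxy-8β,17:9α,13-diepoxylabdane-19,20:15,16-diolide, via hydroxy butenolide 31 (not isolated)
Conditions: TBAF, THF, 0 °C to rt
Reagents that add atoms: none
Why: fluoride frees the C16 alkoxide, which lactonises onto the cis ester to the butenolide, and the C9 alkoxide then adds 5-exo to C13 (intramolecular oxa-Michael addition, the biogenesis-type closure of the 9,13-ether), the reversible addition settling C13 under thermodynamic control so that any 13-epimer can be separated and re-equilibrated with base.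

**Step 19**
Reactants: 32 (13R)-6β-acetoxy-8β,17:9α,13-diepoxylabdane-19,20:15,16-diolide
Product: 33 (13R)-6β-acetoxy-8β,17:9α,13:15,16-triepoxy-15-hydroxylabdan-19,20-olide
Conditions: Sia2BH, THF, 0 °C to rt; H2O2, pH 7 buffer
Reagents that add atoms: none
Why: disiamylborane reduces the unhindered γ-lactone to the lactol and leaves the acetate, the hindered δ-lactone and the epoxide untouched (chemoselective lactone-to-lactol reduction).

**Step 20**
Reactants: 33 (13R)-6β-acetoxy-8β,17:9α,13:15,16-triepoxy-15-hydroxylabdan-19,20-olide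
Product: 35 nepetaefolin, via lactol mesylate 34 (not isolated)
Conditions: MsCl, Et3N, CH2Cl2, −20 °C to rt
Reagents that add atoms: none
Why: the lactol mesylate ionises to the C15 oxocarbenium ion and the amine removes a C14 proton (dehydration of a lactol to a 2,3-dihydrofuran, as in glycal formation), under base throughout so the acid-labile enol ether cannot open to the furan.

**Compound list**
1 | (2R)-2-(chloromethyl)oxirane, (R)-epichlorohydrin | ClC[C@H]1CO1 | starting material
2 | ethynyl(trimethyl)silane | C#C[Si](C)(C)C | starting material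
3 | (2R)-1-chloro-5-(trimethylsilyl)pent-4-yn-2-ol | ClC[C@H](O)CC#C[Si](C)(C)C | intermediate
4 | (2R)-2-(prop-2-yn-1-yl)oxirane | C#CC[C@@H]1CO1 | intermediate
5 | (3R)-hex-1-en-5-yn-3-ol | C=C[C@H](O)CC#C | intermediate
6 | dimethylaluminium (3R,5E)-6-(dimethylalumanyl)-5-methylhexa-1,5-dien-3-olate | C=C[C@H](O[Al](C)C)C/C(C)=C/[Al](C)C | intermediate
7 | (3R,5E)-6-iodo-5-methylhexa-1,5-dien-3-ol | C=C[C@H](O)C/C(C)=C/I | intermediate
8 | tert-butyl(dimethyl)(prop-2-yn-1-yloxy)silane | C#CCO[Si](C)(C)C(C)(C)C | starting material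
9 | methyl 4-{[tert-butyl(dimethyl)silyl]oxy}but-2-ynoate | COC(=O)C#CCO[Si](C)(C)C(C)(C)C | intermediate
10 | methyl (2Z)-3-({[tert-butyl(dimethyl)silyl]oxy}methyl)penta-2,4-dienoate | C=C/C(CO[Si](C)(C)C(C)(C)C)=C/C(=O)OC | intermediate
11 | methyl (2Z)-5-(9-borabicyclo[3.3.1]nonan-9-yl)-3-({[tert-butyl(dimethyl)silyl]oxy}methyl)pent-2-enoate | COC(=O)/C=C(/CCB1C2CCCC1CCC2)CO[Si](C)(C)C(C)(C)C | intermediate
12 | methyl (2Z,6E,9R)-3-({[tert-butyl(dimethyl)silyl]oxy}methyl)-9-hydroxy-7-methylundeca-2,6,10-trienoate | C=C[C@H](O)C/C(C)=C/CC/C(CO[Si](C)(C)C(C)(C)C)=C/C(=O)OC | intermediate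
13 | ethoxyethene (ethyl vinyl ether) | C=COCC | starting material
14 | methyl (2Z,6E,9R)-3-({[tert-butyl(dimethyl)silyl]oxy}methyl)-9-(ethenyloxy)-7-methylundeca-2,6,10-trienoate | C=C[C@H](OC=C)C/C(C)=C/CC/C(CO[Si](C)(C)C(C)(C)C)=C/C(=O)OC | intermediate
15 | 2-methylidenepropane-1,3-diol | C=C(CO)CO | starting material
16 | methyl (2Z,6E,9R)-3-({[tert-butyl(dimethyl)silyl]oxy}methyl)-9-(1-{[2-(hydroxymethyl)prop-2-en-1-yl]oxy}ethoxy)-7-methylundeca-2,6,10-trienoate (both acetal epimers) | C=C[C@H](OC(C)OCC(=C)CO)C/C(C)=C/CC/C(CO[Si](C)(C)C(C)(C)C)=C/C(=O)OC | intermediate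
17 | methyl (2Z,6E,9R)-9-(1-{[2-(bromomethyl)prop-2-en-1-yl]oxy}ethoxy)-3-({[tert-butyl(dimethyl)silyl]oxy}methyl)-7-methylundeca-2,6,10-trienoate | C=C[C@H](OC(C)OCC(=C)CBr)C/C(C)=C/CC/C(CO[Si](C)(C)C(C)(C)C)=C/C(=O)OC | intermediate
18 | methyl 2-methyl-3-oxobutanoate | COC(=O)C(C)C(C)=O | starting material
19 | methyl (2Z,6E,9R)-3-({[tert-butyl(dimethyl)silyl]oxy}methyl)-9-{1-[(7-methoxy-6-methyl-2-methylidene-5,7-dioxoheptyl)oxy]ethoxy}-7-methylundeca-2,6,10-trienoate | C=C[C@H](OC(C)OCC(=C)CCC(=O)C(C)C(=O)OC)C/C(C)=C/CC/C(CO[Si](C)(C)C(C)(C)C)=C/C(=O)OC | intermediate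
20 | methyl (2Z,6E)-3-({[tert-butyl(dimethyl)silyl]oxy}methyl)-8-[(4R)-6-(5-methoxy-4-methyl-3,5-dioxopentyl)-2-methyl-4,7-dihydro-1,3-dioxepin-4-yl]-7-methylocta-2,6-dienoate | CC1OCC(CCC(=O)C(C)C(=O)OC)=C[C@@H](C/C(C)=C/CC/C(CO[Si](C)(C)C(C)(C)C)=C/C(=O)OC)O1 | intermediate
21 | dimethyl (13Z)-16-{[tert-butyl(dimethyl)silyl]oxy}-6β,20-(ethylidenedioxy)-3-oxolabda-8(17),13-diene-15,19-dioate | CC(OC3)O[C@@H]1CC(=C)[C@H](CC/C(CO[Si](C)(C)C(C)(C)C)=C/C(=O)OC)[C@]36CCC(=O)[C@](C)(C(=O)OC)[C@H]16 | intermediate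
22 | 3-(4-methylbenzenesulfonyl)hydrazone of 21 | CC(OC3)O[C@@H]1CC(=C)[C@H](CC/C(CO[Si](C)(C)C(C)(C)C)=C/C(=O)OC)[C@]36CCC(=NNS(=O)(=O)c7ccc(C)cc7)[C@](C)(C(=O)OC)[C@H]16 | intermediate
23 | dimethyl (13Z)-16-{[tert-butyl(dimethyl)silyl]oxy}-6β,20-(ethylidenedioxy)labda-8(17),13-diene-15,19-dioate | CC(OC3)O[C@@H]1CC(=C)[C@H](CC/C(CO[Si](C)(C)C(C)(C)C)=C/C(=O)OC)[C@]36CCC[C@](C)(C(=O)OC)[C@H]16 | intermediate
24 | 2-methyl-1,3-dioxepan-2-ylium tetrafluoroborate bridging O6 and O20 of 23 | CC(OC3)=[O+][C@@H]1CC(=C)[C@H](CC/C(CO[Si](C)(C)C(C)(C)C)=C/C(=O)OC)[C@]36CCC[C@](C)(C(=O)OC)[C@H]16.F[B-](F)(F)F | intermediate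
25 | dimethyl (13Z)-6β-acetoxy-16-{[tert-butyl(dimethyl)silyl]oxy}-20-hydroxylabda-8(17),13-diene-15,19-dioate | CC(=O)O[C@@H]1CC(=C)[C@H](CC/C(CO[Si](C)(C)C(C)(C)C)=C/C(=O)OC)[C@@]6(CO)CCC[C@](C)(C(=O)OC)[C@H]16 | intermediate
26 | methyl (13Z)-6β-acetoxy-16-{[tert-butyl(dimethyl)silyl]oxy}-19-oxo-19,20-epoxylabda-8(17),13-dien-15-oate | CC(=O)O[C@@H]1CC(=C)[C@H](CC/C(CO[Si](C)(C)C(C)(C)C)=C/C(=O)OC)[C@]36CCC[C@](C)(C(=O)OC3)[C@H]16 | intermediate
27 | methyl (13Z)-6β-acetoxy-16-{[tert-butyl(dimethyl)silyl]oxy}-8,19-dioxo-19,20-epoxy-17-norlabd-13-en-15-oate | CC(=O)O[C@@H]1CC(=O)[C@H](CC/C(CO[Si](C)(C)C(C)(C)C)=C/C(=O)OC)[C@]36CCC[C@](C)(C(=O)OC3)[C@H]16 | intermediate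
28 | 8-(trimethylsilyloxy)-8(9)-ene (silyl enol ether) of 27 | CC(=O)O[C@@H]1CC(O[Si](C)(C)C)=C(CC/C(CO[Si](C)(C)C(C)(C)C)=C/C(=O)OC)[C@]36CCC[C@](C)(C(=O)OC3)[C@H]16 | intermediate
29 | methyl (13Z)-6β-acetoxy-9α-hydroxy-16-{[tert-butyl(dimethyl)silyl]oxy}-8,19-dioxo-19,20-epoxy-17-norlabd-13-en-15-oate | CC(=O)O[C@@H]1CC(=O)[C@](O)(CC/C(CO[Si](C)(C)C(C)(C)C)=C/C(=O)OC)[C@]36CCC[C@](C)(C(=O)OC3)[C@H]16 | intermediate
30 | methyl (13Z)-6β-acetoxy-8β,17:19,20-diepoxy-9α-hydroxy-16-{[tert-butyl(dimethyl)silyl]oxy}-19-oxolabd-13-en-15-oate | CC(=O)O[C@@H]1C[C@@]2(CO2)[C@](O)(CC/C(CO[Si](C)(C)C(C)(C)C)=C/C(=O)OC)[C@]36CCC[C@](C)(C(=O)OC3)[C@H]16 | intermediate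
31 | 6β-acetoxy-8β,17-epoxy-9α-hydroxylabd-13-ene-19,20:15,16-diolide | CC(=O)O[C@@H]1C[C@@]2(CO2)[C@](O)(CCC4=CC(=O)OC4)[C@]36CCC[C@](C)(C(=O)OC3)[C@H]16 | intermediate
32 | (13R)-6β-acetoxy-8β,17:9α,13-diepoxylabdane-19,20:15,16-diolide | CC(=O)O[C@@H]1C[C@@]2(CO2)[C@]4(CC[C@]5(CC(=O)OC5)O4)[C@]36CCC[C@](C)(C(=O)OC3)[C@H]16 | intermediate
33 | (13R)-6β-acetoxy-8β,17:9α,13:15,16-triepoxy-15-hydroxylabdan-19,20-olide (both C15 epimers) | CC(=O)O[C@@H]1C[C@@]2(CO2)[C@]4(CC[C@]5(CC(O)OC5)O4)[C@]36CCC[C@](C)(C(=O)OC3)[C@H]16 | intermediate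
34 | 15-methanesulfonate of 33 | CC(=O)O[C@@H]1C[C@@]2(CO2)[C@]4(CC[C@]5(CC(OS(C)(=O)=O)OC5)O4)[C@]36CCC[C@](C)(C(=O)OC3)[C@H]16 | intermediate
35 | nepetaefolin, (13R)-6β-acetoxy-8β,17:9α,13:15,16-triepoxylabd-14-en-19,20-olide | CC(=O)O[C@@H]1C[C@@]2(CO2)[C@]2(CC[C@]3(C=COC3)O2)[C@]23CCC[C@](C)(C(=O)OC2)[C@H]13 | target

**Step count and risks**
Total step count: 20. Longest linear sequence: 18 steps (steps 1–3 and 6–20; steps 4 and 5 are the side-chain branch).

The three steps most likely to fail: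

Step 12. The first radical addition must occur anti to the C6 side chain and the second closure must form a bridged ring, and either may fail. The fallback sets out from 20. Bromination of the β-keto ester (N-bromosuccinimide, Mg(ClO4)2 cat., MeCN) gives the tertiary α-bromo β-keto ester F1. Irradiation with blue light in the presence of fac-Ir(ppy)3 (1 mol %) and 2,6-lutidine in MeCN then generates the same C4 radical reductively. The C8 radical is oxidised by the tetravalent iridium complex of the catalytic cycle and loses a proton (photoredox radical–polar crossover bicyclisation). The fallback comes back to the route at 21.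

Step 14. Hydride abstraction may be unselective, or the orthoacid may collapse the wrong way. The fallback sets out from 23. Excess ozone (EtOAc, −78 to −20 °C, then Me2S) cleaves the 8(17)-alkene and also inserts into the acetal C–H bond, and the hydrotrioxide collapses to the keto hydroxy acetate F2. PPTS in warm benzene then closes the δ-lactone. The fallback comes back to the route at 27.

Step 16. Enolisation may go towards C7 instead of C9, and the later methylene transfer of step 17 depends on the same ketone. The fallback sets out from 26. Dye-sensitised photo-oxygenation (O2, tetraphenylporphyrin, visible light, CH2Cl2, 0 °C; Schenck ene reaction) gives the allylic 17-hydroperoxide F3, and PPh3 reduces it to the 8(9)-en-17-alcohol F4. VO(acac)2 with t-BuOOH epoxidises the open α face to the 8α,9α-epoxy-17-alcohol F5. TBAF in THF then triggers a Payne rearrangement: the 17-alkoxide attacks C8 from the β face and gives the 8β,17-epoxide and the 9α-alkoxide, that is the alkoxide of 30. Desilylation, lactonisation and oxa-Michael addition follow as in step 18. The fallback comes back to the route at 32, and steps 15–17 are then not needed.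

**Further compounds**
F1 | step 12 | methyl (2Z,6E)-8-[(4R)-6-(4-bromo-5-methoxy-4-methyl-3,5-dioxopentyl)-2-methyl-4,7-dihydro-1,3-dioxepin-4-yl]-3-({[tert-butyl(dimethyl)silyl]oxy}methyl)-7-methylocta-2,6-dienoate | CC1OCC(CCC(=O)C(C)(Br)C(=O)OC)=C[C@@H](C/C(C)=C/CC/C(CO[Si](C)(C)C(C)(C)C)=C/C(=O)OC)O1
F2 | step 14 | dimethyl (13Z)-6β-acetoxy-16-{[tert-butyl(dimethyl)silyl]oxy}-20-hydroxy-8-oxo-17-norlabd-13-ene-15,19-dioate | CC(=O)O[C@@H]1CC(=O)[C@H](CC/C(CO[Si](C)(C)C(C)(C)C)=C/C(=O)OC)[C@@]6(CO)CCC[C@](C)(C(=O)OC)[C@H]16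
F3 | step 16 | methyl (13Z)-6β-acetoxy-16-{[tert-butyl(dimethyl)silyl]oxy}-17-hydroperoxy-19-oxo-19,20-epoxylabda-8,13-dien-15-oate | CC(=O)O[C@@H]1CC(COO)=C(CC/C(CO[Si](C)(C)C(C)(C)C)=C/C(=O)OC)[C@]36CCC[C@](C)(C(=O)OC3)[C@H]16
F4 | step 16 | methyl (13Z)-6β-acetoxy-16-{[tert-butyl(dimethyl)silyl]oxy}-17-hydroxy-19-oxo-19,20-epoxylabda-8,13-dien-15-oate | CC(=O)O[C@@H]1CC(CO)=C(CC/C(CO[Si](C)(C)C(C)(C)C)=C/C(=O)OC)[C@]36CCC[C@](C)(C(=O)OC3)[C@H]16
F5 | step 16 | methyl (13Z)-6β-acetoxy-8α,9α:19,20-diepoxy-16-{[tert-butyl(dimethyl)silyl]oxy}-17-hydroxy-19-oxolabd-13-en-15-oate | CC(=O)O[C@@H]1C[C@@]7(CO)O[C@@]7(CC/C(CO[Si](C)(C)C(C)(C)C)=C/C(=O)OC)[C@]36CCC[C@](C)(C(=O)OC3)[C@H]16
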